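## Structural features

The target is a methylene-bridged hetero-dimer of an acylphloroglucinol and a 6-ethyl-4-hydroxy-5-methyl-2H-pyran-2-one, joined by one CH2 between C7 of the arene and C3' of the pyranone ring. The benzene ring is fully substituted: it is fused at C3a/C7a to a 2,3-dihydrofuran ring (O1, C2, C3), carries phenols at C4 and C6 with the isobutyryl ketone at C5 between them, and bears the bridge at C7, so O1 is para to the ketone. The only stereocentre is C2 (R), which bears the isopropenyl group; with no neighbouring stereocentre, its configuration must come from a reagent or catalyst. Fragile points are the 1,1-disubstituted alkene (acid gives a tertiary cation, and migration into conjugation leads to the 2-isopropylbenzofuran), the allylic aryl ether C2–O1, the oxidation-prone phloroglucinol, and the methylene bridge, which can be lost by retro-reaction. The real difficulties are three: the single-enantiomer 2-isopropenyl-dihydrobenzofuran with the alkene kept terminal, the placement of O1 para rather than ortho to the acyl group on a ring with three near-equivalent oxygens, and the union of two carbon nucleophiles through one carbon without homo-coupling. The key step uses the fact that O1–C2(H)–C(CH3)=CH2 is the ring-contracted, dehydrated isomer of the O1–C(CH3)2–CH(OH) unit of a 2,2-dimethylchroman-3-ol. Moving O1 from the quaternary carbon to the carbinol carbon makes the five-membered ring, the stereocentre and the alkene in one operation. The chroman-3-ol comes from a 2,2-dimethylchromene, a cis-disubstituted conjugated alkene of the kind that chiral (salen)MnCl (trivalent manganese) epoxidises with high selectivity.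

## Logic of the disconnections

**22 to 16 and 20.** The bond between the bridging methylene carbon and C3' is cut. Both halves are carbon nucleophiles at exactly these positions, so one of them must hold the one-carbon electrophile. Placing it on C7 as an aminomethyl group gives a latent ortho-quinone methide on the only partner that has no other free ring position. The gain is convergence in the last step, two halves of similar size, one achiral, and no protecting group. The forward step must lose amine from 16 at a temperature that C2 and the isopropenyl group tolerate, and 20 must attack through carbon.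

**20 to 18 and 19, then 18 to 17.** Bonds C4'–C5' and O1'–C2' are cut, then the O–Si bond. A symmetrical five-carbon ketone and a three-carbon diacid chloride contain all the atoms, so no regiochemical question arises. The forward step needs C-acylation of 18 before ring closure through oxygen.

**16 to 15 to 14.** The C7–CH2 bond is cut and the two O–Si bonds are restored. C7 is the only unsubstituted ring carbon of 15, so aminomethylation needs no control. The demand is that fluoride and the iminium reagent leave C2 and the alkene untouched.

**14 to 11 (strategic).** O1 is disconnected from C2 and reconnected to the carbon that carries the two methyl groups. This turns the dihydrofuran into a 2,2-dimethylchroman-3-ol and the alkene into a gem-dimethyl group. The gain is that the stereocentre becomes a secondary carbinol next to a benzylic carbon, which chromene epoxidation delivers. The forward step must achieve oxygen participation with inversion, in preference to elimination toward C4 and methyl shift, and must lose the proton from a methyl group.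

**11 to 10 to 9.** The benzylic C4–O bond is re-formed to give the epoxide, and then both C–O bonds of the epoxide are cut. The gain is an achiral, flat chromene, so all asymmetry is introduced by the catalyst. The demands are a high facial preference on 9, survival of a very electron-rich benzylic epoxide, and hydrogenolysis only at C4.

**9 to 6.** The C4–C4a bond is cut and the pyran ring is opened to an aryl 1,1-dimethylpropargyl ether. The oxygen that ends up in the ring is then defined by where the ether sits. Both ortho carbons are equivalent and both flanking oxygens are silylated in 6, so only one chromene can form. The demand is a clean thermal cascade in the presence of two aryl silyl ethers.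

**6 to 5 to 3 and 4.** The two O–Si bonds and the aryl O–C(tertiary) bond are cut. The hydroxyl para to the ketone in 3 is the most acidic and the only one outside the hydrogen-bonded chelate, so it can be etherified selectively. The demand is mono-O-alkylation of an ambident polyphenol.

**3 to 1 and 2.** The aryl–carbonyl bond is cut. The symmetry of 1 makes the acylation position-independent, and the product is deactivated toward a second acylation.

## Other disconnections considered

**Alternative 1:** The cut runs through the benzene ring: bonds C7a–C7 and C6–C5 (and C7a–C3a in the final electrocyclic closure) would be made from 3-ethoxy-4-(3-methylbut-2-enyl)cyclobut-2-en-1-one A1 and triisopropyl(3-methoxyprop-1-ynyloxy)silane A2. Heating them should open A1 to a vinylketene, add the alkyne in a [2+2] step, open the new four-membered ring and close the dienylketene to 3-ethoxy-2-(3-methylbut-2-enyl)-6-(methoxymethyl)-5-(triisopropylsilyloxy)phenol A3.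

- In favour: the substitution pattern of the arene is fixed by connectivity, and the three oxygens emerge differentiated (free OH as the future O1, ethoxy at the future C4, silyloxy at the future C6). On this point the alternative is better than the chosen plan, which relies on the para-selective etherification of step 2. The bridging carbon is already on C7.
- Against: the benzannulation makes neither the dihydrofuran ring, nor the stereocentre, nor the C5 ketone. A3 would still need an asymmetric oxidation of the prenyl group with ring closure and a regioselective dehydration (or the same ring contraction), and a late acylation at the crowded C5. It would also need cleavage of an aryl ethyl ether, which calls for reagents of the BBr3 type that the isopropenyl group and the allylic ether are unlikely to tolerate, and activation of a benzylic methyl ether. A1 and A2 each need several steps.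
- Comparison: on structure, the alternative rebuilds a phloroglucinol that can be bought. On mechanism, the pericyclic cascade is as dependable as any step of the chosen route (equal). On step economy it should be longer by a wide margin, and it leaves C2 unsolved.

**Alternative 2:** The cut is bond C4–C5 of the benzene ring. Methoxide would make the diketone carbon of methyl (5R)-2-(5-methyl-2,4-dioxohexyl)-5-(prop-1-en-2-yl)-4,5-dihydrofuran-3-carboxylate A4 attack its own ester carbonyl. Loss of methanol and enolisation would give 1-[(2R)-4,6-dihydroxy-2-(prop-1-en-2-yl)-2,3-dihydrobenzofuran-5-yl]-2-methylpropan-1-one A5, which is the same structure as 15.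

- In favour: it is polyketide-like and free of protecting groups. The acyl group, O1 and the free C7 position are placed by connectivity, which is equal to or better than the chosen plan on regiochemistry. The stereocentre exists before the electron-rich arene does, so no labile aryl epoxide is handled.
- Against: the difficulty moves into A4. An enantioenriched 5-isopropenyl-4,5-dihydrofuran-3-carboxylate with a 1,3-diketone side chain must be assembled from a poly-carbonyl anion with several acidic sites and a chiral C5 electrophile, with C- versus O-alkylation and positional questions of its own. Under methoxide the β-alkoxyacrylate could open by retro-oxa-Michael reaction, which would endanger the allylic stereocentre, and aldol closures compete with the desired Claisen closure.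
- Comparison: the key step is mechanistically plausible but harder to predict than a triflate displacement in a rigid ring. Its step count is at best equal, and only if A4 were available in about five steps.

**Alternative 3:** The cut is in the pyranone ring: bonds C4'–C5' and O1'–C2'. The precursor would be the acid chloride A6, a 3-(chlorocarbonyl)-3,4-dihydrocoumarin formed between O6 and C7 of the (2R)-4-silyloxy-5-isobutyryl-2-isopropenyl-dihydrobenzofuran. It would C-acylate 18, and the new enol oxygen would then attack the aryl lactone carbonyl, closing the pyranone and releasing the C6 phenol to give the 4-O-tert-butyldimethylsilyl ether of the target A7.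

- In favour: the bridging carbon is an sp3 malonate carbon from the start, so no quinone methide is needed and homo-coupling is excluded, which is better than the chosen end-game on this point. The C-acylation of a silyl enol ether by a malonyl chloride is the same reaction type as step 11 (equal). The lactone serves as both protecting group and leaving group.
- Against: A6 still requires the complete dihydrobenzofuran, so it replaces only the end-game and not the ring contraction. Making A6 needs attachment of a malonate at C7, lactonisation onto one of two similar phenols, selective protection of the other, and acid chloride formation next to an acid-sensitive alkene. Ring closure by attack on an aryl ester is less established than closure on an acid chloride, and a final desilylation is added.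
- Comparison: it is structurally elegant, but longer by several steps than steps 9 and 12.

Key step: step 7

**Remarks on the chemistry**

- Chroman numbering is used up to compound 13 and benzofuran numbering from 14 on. C3 of the chroman becomes C2 of the benzofuran.
- Assumption: the facial sense of the (salen)MnCl epoxidation follows the established behaviour of 2,2-dimethylchromenes, for which the (S,S)-catalyst gives the (3S,4S)-epoxide. If 9 responded in the opposite sense, the (R,R)-catalyst would be used.
- Stereoelectronic correction: the conformer that reacts in step 7 has the C3 leaving group pseudo-equatorial. Only then is the C3–O bond antiperiplanar to the O1–C2 ring bond. A pseudo-axial leaving group is antiperiplanar to the axial C2 methyl and the axial C4 hydrogen.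
- Change before the key step: the chromene is built by a propargyl ether rearrangement with both ortho oxygens blocked, so the position of the ring oxygen does not depend on an isomer separation. The condensation with 3-methylbut-2-enal is kept as a fallback.

## Route

Step 1
Reactants: 1 phloroglucinol; 2 isobutyryl chloride
Product: 3 2-methyl-1-(2,4,6-trihydroxyphenyl)propan-1-one
Conditions: AlCl3 (4 equiv), PhNO2, 25 → 65 °C; then ice/aq. HCl
Reagents that add atoms: none
Why: Friedel–Crafts C-acylation of a symmetrical, very electron-rich arene; the ketone formed is chelated to aluminium and deactivates the ring, so monoacylation is expected and no positional issue exists.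

Step 2
Reactants: 3 2-methyl-1-(2,4,6-trihydroxyphenyl)propan-1-one; 4 3-chloro-3-methylbut-1-yne
Product: 5 1-[2,6-dihydroxy-4-(2-methylbut-3-yn-2-yloxy)phenyl]-2-methylpropan-1-one
Conditions: DBU (1.2 equiv), CuCl2·2H2O (1 mol%), MeCN, −5 → 0 °C
Reagents that add atoms: none
Why: Copper-catalysed propargylic etherification of a phenol with a tertiary propargylic chloride; with about one equivalent of amidine base only the most acidic hydroxyl of 3 is ionised, the one para to the ketone and outside the chelate, so the ether should form at that oxygen. This choice fixes which oxygen becomes O1.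

Step 3
Reactants: 5 1-[2,6-dihydroxy-4-(2-methylbut-3-yn-2-yloxy)phenyl]-2-methylpropan-1-one
Product: 6 1-[2,6-bis(tert-butyldimethylsilyloxy)-4-(2-methylbut-3-yn-2-yloxy)phenyl]-2-methylpropan-1-one
Conditions: TBSCl (3 equiv), imidazole (6 equiv), DMAP (cat.), DMF, 40 °C
Reagents that add atoms: tert-butyldimethylsilyl chloride, C[Si](C)(Cl)C(C)(C)C
Why: Standard silylation of phenols; the chelated hydroxyl reacts more slowly, hence excess reagent, DMAP and mild warming. The two silyl ethers block the ortho oxygens before the rearrangement and later protect the phenols from the oxidant and from Tf2O.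

Step 4
Reactants: 6 1-[2,6-bis(tert-butyldimethylsilyloxy)-4-(2-methylbut-3-yn-2-yloxy)phenyl]-2-methylpropan-1-one
Product: 9 1-[5,7-bis(tert-butyldimethylsilyloxy)-2,2-dimethyl-2H-chromen-6-yl]-2-methylpropan-1-one, via ortho-allenylphenol 7 (not isolated), via ortho-quinone methide 8 (not isolated)
Conditions: o-xylene, 140 °C, Ar
Reagents that add atoms: none
Why: Thermal aryl propargyl ether Claisen rearrangement ([3,3] shift to one of two equivalent ortho carbons, rearomatisation to 7), then 1,5-hydrogen shift from the only free hydroxyl to the allene centre (8) and oxa-6π electrocyclisation. Both flanking oxygens carry silicon, so only the para oxygen can close the pyran ring and a single chromene constitution is possible.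

Step 5
Reactants: 9 1-[5,7-bis(tert-butyldimethylsilyloxy)-2,2-dimethyl-2H-chromen-6-yl]-2-methylpropan-1-one
Product: 10 1-[(3S,4S)-5,7-bis(tert-butyldimethylsilyloxy)-3,4-epoxy-2,2-dimethylchroman-6-yl]-2-methylpropan-1-one
Conditions: chloro[(S,S)-N,N'-bis(3,5-di-tert-butylsalicylidene)cyclohexane-1,2-diaminato]manganese, (S,S)-(salen)MnCl, trivalent manganese (5 mol%), NMO (5 equiv), mCPBA (2 equiv), CH2Cl2, −78 °C; cold aq. NaOH wash, no silica chromatography
Reagents that add atoms: 3-chloroperoxybenzoic acid, OOC(=O)c1cccc(Cl)c1
Why: Jacobsen epoxidation of a cis-disubstituted, aryl-conjugated 2,2-dimethylchromene, a substrate class this catalyst handles well; the (S,S)-ligand should direct oxygen transfer from the pentavalent oxomanganese species to the face that gives the (3S,4S)-epoxide, which sets the configuration that becomes C2 of the target. The anhydrous peracid/N-oxide variant at low temperature avoids aqueous hypochlorite and base (silyl ether hydrolysis, ring chlorination) and buffers the acid that would open the electron-rich epoxide.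

Step 6
Reactants: 10 1-[(3S,4S)-5,7-bis(tert-butyldimethylsilyloxy)-3,4-epoxy-2,2-dimethylchroman-6-yl]-2-methylpropan-1-one
Product: 11 1-[(3S)-5,7-bis(tert-butyldimethylsilyloxy)-3-hydroxy-2,2-dimethylchroman-6-yl]-2-methylpropan-1-one
Conditions: H2 (1 atm), 10% Pd/C, Et3N (1 equiv), EtOAc, 0 °C → rt
Reagents that add atoms: none
Why: Heterogeneous hydrogenolysis cleaves only the benzylic C4–O bond of the aryl epoxide; the C3–O bond is untouched, so the 3S configuration is retained. The hindered aryl ketone and the silyl ethers should be inert at one atmosphere, and the amine suppresses acid-catalysed isomerisation of the epoxide.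

Step 7
Reactants: 11 1-[(3S)-5,7-bis(tert-butyldimethylsilyloxy)-3-hydroxy-2,2-dimethylchroman-6-yl]-2-methylpropan-1-one
Product: 14 1-[(2R)-4,6-bis(tert-butyldimethylsilyloxy)-2-(prop-1-en-2-yl)-2,3-dihydro-1-benzofuran-5-yl]-2-methylpropan-1-one, via C3 triflate 12 (not isolated), via oxiranium triflate 13 (not isolated)
Conditions: Tf2O (1.15 equiv), 2,6-di-tert-butyl-4-methylpyridine (3 equiv), CH2Cl2, −78 °C, then slowly to 0 °C; aq. NaHCO3
Reagents that add atoms: none
Why: Tf2O converts the hindered C3 hydroxyl of 11 into triflate 12 at −78 °C without touching the 3S configuration. In the half-chair with the C3–OTf bond pseudo-equatorial, that bond is antiperiplanar to the O1–C2 ring bond, so O1 displaces triflate from the rear in a 3-exo-tet closure and gives the bridged aryl-oxiranium ion 13, whose positive charge lies largely on the quaternary carbon. The hindered pyridine then removes a proton from a methyl group whose C–H bond is antiperiplanar to the breaking O1–CMe2 bond; this E2-like opening leaves O1 on the former C3 and turns CMe2 into the isopropenyl group, so the dihydrofuran ring, the only ring formed, is closed by the 3-exo-tet displacement and revealed by cleavage of the old O1–C2 bond. The closest known reaction type is the solvolytic ring contraction of 3-sulfonyloxy-2,2-dimethylchromans to 2-substituted 2,3-dihydrobenzofurans by participation of the ring oxygen, here ended by proton loss instead of capture by a nucleophile. The stereocentre C2 of 14 is the former C3 and is under substrate control: the intramolecular displacement can only proceed with inversion, and as the priorities of the four groups do not change, 3S becomes 2R. Participation must outrun loss of the axial C4 hydrogen (to chromene 9) and shift of the axial C2 methyl group, both of which start from the pseudo-axial conformer; the half-chairs interconvert fast, and the absence of any small or strong base, the non-nucleophilic solvent and the low temperature should leave participation as the easiest exit. The proton must come from a methyl group and not from C3 of 13, which is secured because the C3–H bond of the three-membered ring cannot become antiperiplanar to the breaking bond and because the six methyl hydrogens are the most accessible to the bulky base. The two ortho silyl ethers keep the phenols away from Tf2O and twist the C6 ketone out of the ring plane, so that O1, para to it, stays nucleophilic; any 9 that forms is the substrate of step 5 and can be recycled.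

Step 8
Reactants: 14 1-[(2R)-4,6-bis(tert-butyldimethylsilyloxy)-2-(prop-1-en-2-yl)-2,3-dihydro-1-benzofuran-5-yl]-2-methylpropan-1-one
Product: 15 1-[(2R)-4,6-dihydroxy-2-(prop-1-en-2-yl)-2,3-dihydro-1-benzofuran-5-yl]-2-methylpropan-1-one
Conditions: TBAF (2.4 equiv), AcOH (2.4 equiv), THF, 0 °C
Reagents that add atoms: none
Why: Fluoride cleavage of two aryl silyl ethers activated by the ortho carbonyl; acetic acid keeps the medium near neutral so the liberated acylphloroglucinol is not exposed to strong base. Neither the alkene nor the allylic ether at C2 reacts with fluoride.

Step 9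
Reactants: 15 1-[(2R)-4,6-dihydroxy-2-(prop-1-en-2-yl)-2,3-dihydro-1-benzofuran-5-yl]-2-methylpropan-1-one
Product: 16 1-[(2R)-7-[(dimethylamino)methyl]-4,6-dihydroxy-2-(prop-1-en-2-yl)-2,3-dihydro-1-benzofuran-5-yl]-2-methylpropan-1-one
Conditions: CH2=NMe2+ I− (1.2 equiv), CH2Cl2, 0 °C → rt; aq. NaHCO3
Reagents that add atoms: N,N-dimethylmethyleneiminium iodide (Eschenmoser's salt), C=[N+](C)C.[I-]
Why: Phenol Mannich reaction with a preformed iminium salt; C7 is the only unsubstituted ring carbon of 15 and is ortho/para to three oxygens, so the position is unambiguous and the reaction should be fast enough to avoid methylene bridging of two phenols. The amine of 16 takes up the acid released, which protects the isopropenyl group.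

Step 10
Reactants: 17 pentan-3-one
Product: 18 trimethyl(pent-2-en-3-yloxy)silane (E/Z mixture, geometry irrelevant)
Conditions: TMSCl (1.3 equiv), Et3N (2.5 equiv), DMF, 80 °C
Reagents that add atoms: chlorotrimethylsilane, C[Si](C)(C)Cl
Why: Silyl enol ether formation from a symmetrical ketone under equilibrating amine/silyl chloride conditions; there is no regiochemical issue.

Step 11
Reactants: 18 trimethyl(pent-2-en-3-yloxy)silane; 19 malonyl dichloride
Product: 20 6-ethyl-4-hydroxy-5-methyl-2H-pyran-2-one
Conditions: Et2O, −78 °C → rt; aqueous work-up
Reagents that add atoms: none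
Why: 4-Hydroxy-2-pyranone synthesis from a silyl enol ether and malonyl dichloride: C-acylation of the enol ether (bond C4'–C5', silyl chloride lost) is followed by closure of the new enol oxygen onto the second acyl chloride (bond O1'–C2') and enolisation. The symmetrical ketone fixes the 6-ethyl-5-methyl pattern.

Step 12
Reactants: 16 1-[(2R)-7-[(dimethylamino)methyl]-4,6-dihydroxy-2-(prop-1-en-2-yl)-2,3-dihydro-1-benzofuran-5-yl]-2-methylpropan-1-one; 20 6-ethyl-4-hydroxy-5-methyl-2H-pyran-2-one
Product: 22 6-ethyl-4-hydroxy-3-{[(2R)-4,6-dihydroxy-5-(2-methylpropanoyl)-2-(prop-1-en-2-yl)-2,3-dihydro-1-benzofuran-7-yl]methyl}-5-methyl-2H-pyran-2-one (the target), via ortho-quinone methide 21 (not isolated)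
Conditions: 20 (2 equiv), 1,4-dioxane, 90 °C, N2 purge
Reagents that add atoms: none
Why: Thermal loss of dimethylamine from the ortho-hydroxybenzylamine 16, helped by proton transfer from the acidic 20, gives quinone methide 21, which is captured by conjugate addition of C3' of the 4-hydroxypyranone and rearomatises; this is the amine-displacement coupling used for methylene-bridged acylphloroglucinols. Every ring carbon of 16 is substituted, so the methylene can only go to the pyranone, and the near-neutral conditions should spare C2 and the alkene.

## Compound list

1 | phloroglucinol (benzene-1,3,5-triol) | Oc1cc(O)cc(O)c1 | starting material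
2 | isobutyryl chloride (2-methylpropanoyl chloride) | CC(C)C(Cl)=O | starting material
3 | 2-methyl-1-(2,4,6-trihydroxyphenyl)propan-1-one | CC(C)C(=O)c1c(O)cc(O)cc1O | intermediate
4 | 3-chloro-3-methylbut-1-yne | CC(C)(Cl)C#C | starting material
5 | 1-[2,6-dihydroxy-4-(2-methylbut-3-yn-2-yloxy)phenyl]-2-methylpropan-1-one | CC(C)C(=O)c1c(O)cc(OC(C)(C)C#C)cc1O | intermediate
6 | 1-[2,6-bis(tert-butyldimethylsilyloxy)-4-(2-methylbut-3-yn-2-yloxy)phenyl]-2-methylpropan-1-one | CC(C)C(=O)c1c(O[Si](C)(C)C(C)(C)C)cc(OC(C)(C)C#C)cc1O[Si](C)(C)C(C)(C)C | intermediate
7 | 1-[2,6-bis(tert-butyldimethylsilyloxy)-4-hydroxy-3-(3-methylbuta-1,2-dien-1-yl)phenyl]-2-methylpropan-1-one | CC(C)C(=O)c1c(O[Si](C)(C)C(C)(C)C)cc(O)c(C=C=C(C)C)c1O[Si](C)(C)C(C)(C)C | intermediate (not isolated)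
8 | 3,5-bis(tert-butyldimethylsilyloxy)-6-(3-methylbut-2-en-1-ylidene)-4-(2-methylpropanoyl)cyclohexa-2,4-dien-1-one | CC(C)C(=O)C1=C(O[Si](C)(C)C(C)(C)C)C(=CC=C(C)C)C(=O)C=C1O[Si](C)(C)C(C)(C)C | intermediate (not isolated)
9 | 1-[5,7-bis(tert-butyldimethylsilyloxy)-2,2-dimethyl-2H-chromen-6-yl]-2-methylpropan-1-one | CC(C)C(=O)c1c(O[Si](C)(C)C(C)(C)C)cc2OC(C)(C)C=Cc2c1O[Si](C)(C)C(C)(C)C | intermediate
10 | 1-[(3S,4S)-5,7-bis(tert-butyldimethylsilyloxy)-3,4-epoxy-2,2-dimethylchroman-6-yl]-2-methylpropan-1-one | CC1(C)[C@H]2O[C@H]2c3c(O[Si](C)(C)C(C)(C)C)c(C(=O)C(C)C)c(O[Si](C)(C)C(C)(C)C)cc3O1 | intermediate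
11 | 1-[(3S)-5,7-bis(tert-butyldimethylsilyloxy)-3-hydroxy-2,2-dimethylchroman-6-yl]-2-methylpropan-1-one | CC1(C)[C@@H](O)Cc2c(O[Si](C)(C)C(C)(C)C)c(C(=O)C(C)C)c(O[Si](C)(C)C(C)(C)C)cc2O1 | intermediate
12 | (3S)-5,7-bis(tert-butyldimethylsilyloxy)-2,2-dimethyl-6-(2-methylpropanoyl)chroman-3-yl trifluoromethanesulfonate | CC1(C)[C@@H](OS(=O)(=O)C(F)(F)F)Cc2c(O[Si](C)(C)C(C)(C)C)c(C(=O)C(C)C)c(O[Si](C)(C)C(C)(C)C)cc2O1 | intermediate (not isolated)
13 | bridged aryl-oxiranium triflate: O1 bonded to C8a, C2 and C3 (C3 inverted, R) of the 5,7-bis(tert-butyldimethylsilyloxy)-2,2-dimethyl-6-(2-methylpropanoyl)chroman skeleton | CC1(C)[C@H]2Cc3c(O[Si](C)(C)C(C)(C)C)c(C(=O)C(C)C)c(O[Si](C)(C)C(C)(C)C)cc3[O+]12.[O-]S(=O)(=O)C(F)(F)F | intermediate (not isolated)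
14 | 1-[(2R)-4,6-bis(tert-butyldimethylsilyloxy)-2-(prop-1-en-2-yl)-2,3-dihydro-1-benzofuran-5-yl]-2-methylpropan-1-one | C=C(C)[C@H]1Cc2c(O[Si](C)(C)C(C)(C)C)c(C(=O)C(C)C)c(O[Si](C)(C)C(C)(C)C)cc2O1 | intermediate
15 | 1-[(2R)-4,6-dihydroxy-2-(prop-1-en-2-yl)-2,3-dihydro-1-benzofuran-5-yl]-2-methylpropan-1-one | C=C(C)[C@H]1Cc2c(O)c(C(=O)C(C)C)c(O)cc2O1 | intermediate
16 | 1-[(2R)-7-[(dimethylamino)methyl]-4,6-dihydroxy-2-(prop-1-en-2-yl)-2,3-dihydro-1-benzofuran-5-yl]-2-methylpropan-1-one | C=C(C)[C@H]1Cc2c(O)c(C(=O)C(C)C)c(O)c(CN(C)C)c2O1 | intermediate
17 | pentan-3-one | CCC(=O)CC | starting material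
18 | trimethyl(pent-2-en-3-yloxy)silane | CC=C(CC)O[Si](C)(C)C | intermediate
19 | malonyl dichloride (propanedioyl dichloride) | O=C(Cl)CC(Cl)=O | starting material
20 | 6-ethyl-4-hydroxy-5-methyl-2H-pyran-2-one | CCc1oc(=O)cc(O)c1C | intermediate
21 | (2R)-4-hydroxy-7-methylidene-5-(2-methylpropanoyl)-2-(prop-1-en-2-yl)-2,3-dihydro-1-benzofuran-6(7H)-one | C=C(C)[C@H]1CC2=C(O1)C(=C)C(=O)C(C(=O)C(C)C)=C2O | intermediate (not isolated)
22 | 6-ethyl-4-hydroxy-3-{[(2R)-4,6-dihydroxy-5-(2-methylpropanoyl)-2-(prop-1-en-2-yl)-2,3-dihydro-1-benzofuran-7-yl]methyl}-5-methyl-2H-pyran-2-one | C=C(C)[C@H]1Cc2c(O)c(C(=O)C(C)C)c(O)c(Cc3c(O)c(C)c(CC)oc3=O)c2O1 | target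

## Step count and least certain steps

Total step count: 12. Longest linear sequence: 10 (steps 1 to 9 and step 12). The pyranone branch is steps 10 and 11.

**Step 7 (key step).**
- What may go wrong: elimination toward C4 (direct loss of the axial hydrogen, or hydride shift to the strongly stabilised benzylic position followed by proton loss) or migration of the axial C2 methyl group. The triflate spends part of its time pseudo-axial and an aryl ether oxygen is only a moderate neighbouring group. A second failure mode is unselective proton loss from a fully opened tertiary cation, giving the isopropylidene enol ether and then aromatisation to the benzofuran.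
- Fallback: it sets out from 11 and comes back at 14, in two known stages. Mesylation (MsCl, Et3N, CH2Cl2, 0 °C) should give (3S)-5,7-bis(tert-butyldimethylsilyloxy)-2,2-dimethyl-6-(2-methylpropanoyl)chroman-3-yl methanesulfonate F1. Buffered solvolysis of this poorer leaving group in aqueous hexafluoroisopropanol with 2,6-lutidine at about 50 °C removes all base-driven elimination and lets water capture the oxiranium ion at the tertiary carbon. This should give 1-[(2R)-4,6-bis(tert-butyldimethylsilyloxy)-2-(2-hydroxypropan-2-yl)-2,3-dihydro-1-benzofuran-5-yl]-2-methylpropan-1-one F2, again with inversion at the former C3. Dehydration of F2 toward a methyl group (SOCl2, pyridine, 0 °C, or Burgess reagent) then gives 14.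

**Step 2.**
- What may go wrong: alkylation at an ortho oxygen, double alkylation, or C-alkylation of the ambident phloroglucinol anion. The copper catalyst may also be sequestered by the hydroxy-ketone chelate.
- Fallback: it sets out from 3 and comes back at 9. Condensation of 3 with 3-methylbut-2-enal (Ca(OH)2, MeOH, rt, or pyridine, 110 °C; aldol addition, dehydration, oxa-6π closure) should give 1-(5,7-dihydroxy-2,2-dimethyl-2H-chromen-6-yl)-2-methylpropan-1-one F3. Its 8-acyl isomer forms alongside and must be separated, which is the price of this shorter path. Bis-silylation of F3 under the conditions of step 3 gives 9.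

**Step 5.**
- What may go wrong: opening of the very electron-rich benzylic epoxide by the carboxylic acid, the Lewis-acidic manganese complex or silica, and lower facial selectivity caused by the peri silyloxy group at C5.
- Fallback: it sets out from 9 and comes back at 11, bypassing 10 and step 6. Hydroboration–oxidation (BH3·SMe2, THF, 0 °C; NaBO3·4H2O), with boron adding to C3, should give racemic 1-[5,7-bis(tert-butyldimethylsilyloxy)-3-hydroxy-2,2-dimethylchroman-6-yl]-2-methylpropan-1-one F4. Dess–Martin oxidation gives 5,7-bis(tert-butyldimethylsilyloxy)-2,2-dimethyl-6-(2-methylpropanoyl)chroman-3-one F5. Corey–Bakshi–Shibata reduction (BH3·SMe2) then differentiates the quaternary C2 (large) from the benzylic CH2 (small); by the usual model the (R)-oxazaborolidine should give the 3S alcohol 11.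

**Step 12.**
- What may go wrong: self-reaction of quinone methide 21 (dimerisation, or hetero-Diels–Alder addition to an isopropenyl group) or O-alkylation of 20 if carbon attack is slow. Amine loss may also be incomplete at a temperature the substrate tolerates.
- Fallback: it sets out from 15 and 20 and comes back at 22, bypassing 16. The roles are reversed: 20 and Eschenmoser's salt (CH2Cl2, rt) should give 3-[(dimethylamino)methyl]-6-ethyl-4-hydroxy-5-methyl-2H-pyran-2-one F6. On warming with a slight excess of 15 in dioxane, F6 loses dimethylamine and its methylene is taken up by C7 of 15, the only free and most nucleophilic ring position.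

## Further compounds

F1 | step 7 | (3S)-5,7-bis(tert-butyldimethylsilyloxy)-2,2-dimethyl-6-(2-methylpropanoyl)chroman-3-yl methanesulfonate | CC1(C)[C@@H](OS(C)(=O)=O)Cc2c(O[Si](C)(C)C(C)(C)C)c(C(=O)C(C)C)c(O[Si](C)(C)C(C)(C)C)cc2O1
F2 | step 7 | 1-[(2R)-4,6-bis(tert-butyldimethylsilyloxy)-2-(2-hydroxypropan-2-yl)-2,3-dihydro-1-benzofuran-5-yl]-2-methylpropan-1-one | CC(C)(O)[C@H]1Cc2c(O[Si](C)(C)C(C)(C)C)c(C(=O)C(C)C)c(O[Si](C)(C)C(C)(C)C)cc2O1
F3 | step 2 | 1-(5,7-dihydroxy-2,2-dimethyl-2H-chromen-6-yl)-2-methylpropan-1-one | CC(C)C(=O)c1c(O)cc2OC(C)(C)C=Cc2c1O
F4 | step 5 | racemic 1-[5,7-bis(tert-butyldimethylsilyloxy)-3-hydroxy-2,2-dimethylchroman-6-yl]-2-methylpropan-1-one | CC1(C)C(O)Cc2c(O[Si](C)(C)C(C)(C)C)c(C(=O)C(C)C)c(O[Si](C)(C)C(C)(C)C)cc2O1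
F5 | step 5 | 5,7-bis(tert-butyldimethylsilyloxy)-2,2-dimethyl-6-(2-methylpropanoyl)chroman-3-one | CC1(C)C(=O)Cc2c(O[Si](C)(C)C(C)(C)C)c(C(=O)C(C)C)c(O[Si](C)(C)C(C)(C)C)cc2O1
F6 | step 12 | 3-[(dimethylamino)methyl]-6-ethyl-4-hydroxy-5-methyl-2H-pyran-2-one | CCc1oc(=O)c(CN(C)C)c(O)c1C
A1 | alternative 1 | 3-ethoxy-4-(3-methylbut-2-enyl)cyclobut-2-en-1-one | CCOC1=CC(=O)C1CC=C(C)C
A2 | alternative 1 | triisopropyl(3-methoxyprop-1-ynyloxy)silane | COCC#CO[Si](C(C)C)(C(C)C)C(C)C
A3 | alternative 1 | 3-ethoxy-2-(3-methylbut-2-enyl)-6-(methoxymethyl)-5-(triisopropylsilyloxy)phenol | Oc1c(COC)c(O[Si](C(C)C)(C(C)C)C(C)C)cc(OCC)c1CC=C(C)C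
A4 | alternative 2 | methyl (5R)-2-(5-methyl-2,4-dioxohexyl)-5-(prop-1-en-2-yl)-4,5-dihydrofuran-3-carboxylate | C=C(C)[C@H]1CC(C(=O)OC)=C(CC(=O)CC(=O)C(C)C)O1
A5 | alternative 2 | 1-[(2R)-4,6-dihydroxy-2-(prop-1-en-2-yl)-2,3-dihydro-1-benzofuran-5-yl]-2-methylpropan-1-one (same structure as 15) | C=C(C)[C@H]1Cc2c(O)c(C(=O)C(C)C)c(O)cc2O1
A6 | alternative 3 | 3-(chlorocarbonyl)-3,4-dihydrocoumarin formed between O6 and C7 of (2R)-4-(tert-butyldimethylsilyloxy)-5-(2-methylpropanoyl)-2-(prop-1-en-2-yl)-2,3-dihydro-1-benzofuran (malonate carbon unassigned) | C=C(C)[C@H]1Cc2c(O[Si](C)(C)C(C)(C)C)c(C(=O)C(C)C)c3OC(=O)C(C(Cl)=O)Cc3c2O1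
A7 | alternative 3 | 4-O-tert-butyldimethylsilyl ether of the target | C=C(C)[C@H]1Cc2c(O[Si](C)(C)C(C)(C)C)c(C(=O)C(C)C)c(O)c(Cc3c(O)c(C)c(CC)oc3=O)c2O1
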